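**Strategy.** The trans-3,4-dibenzyl pattern of the oxolane (tetrahydrofuran) ring is traced back to a temporary cyclohexene. The chain C7–C3–C4–C7' of the target, with the ring carbons C2 and C5 hanging from C3 and C4, is read as four adjacent ring carbons plus two ester carbons of a Diels–Alder adduct. One catalytic enantioselective [4+2] addition of diethyl fumarate to an (E,E)-1,4-bis(3,4-dimethoxyphenyl)butadiene forges C3–C7 and C4–C7' together and fixes the (3R,4R) trans pair. The alkene of the adduct is then cleaved and its two carbons are expelled as CO, which leaves benzylic CH2 groups; ester reduction and cyclodehydration close the oxolane ring.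

Key step: step 3

Numbering used for the target: oxolane O1, C2–C5; C7 is the benzylic carbon on C3 and C7' the one on C4. The target is (3R,4R).

Assumption: the facial sense of the boron catalyst is taken from the accepted binding model for its ester complexes (carbonyl on boron anti to OEt, α-C–H···O contact, s-trans enoate); on that model the (R)-configured catalyst leaves the Re,Re face of the fumarate open and gives the (1R,2R) adduct.

**Step 1**
Reactants: 1 3,4-dimethoxybenzyl chloride
Product: 2 diethyl (3,4-dimethoxybenzyl)phosphonate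
Conditions: P(OEt)3 (1.3 equiv), neat, 140 °C, EtCl distilled out
Reagents that add atoms: triethyl phosphite, CCOP(OCC)OCC
Why: Michaelis–Arbuzov reaction: phosphorus displaces the activated benzylic chloride and chloride then dealkylates the ethoxyphosphonium ion to the phosphonate; no stereocenter is formed.

**Step 2**
Reactants: 2 diethyl (3,4-dimethoxybenzyl)phosphonate; 3 (E)-3-(3,4-dimethoxyphenyl)prop-2-enal (3,4-dimethoxycinnamaldehyde)
Product: 4 (1E,3E)-1,4-bis(3,4-dimethoxyphenyl)buta-1,3-diene
Conditions: t-BuOK (1.1 equiv), THF, 0 °C → rt; crystallisation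
Reagents that add atoms: none
Why: Horner–Wadsworth–Emmons olefination: the benzylic phosphonate anion adds reversibly to the enal carbonyl and eliminates through the less crowded oxaphosphetane, so the new alkene should be E while the E alkene of 3 is untouched, and the symmetric E,E diene can be freed of minor isomers by crystallisation.

**Step 3**
Reactants: 4 (1E,3E)-1,4-bis(3,4-dimethoxyphenyl)buta-1,3-diene; 5 diethyl fumarate (1.5 equiv)
Product: 6 diethyl (1R,2R,3R,6S)-3,6-bis(3,4-dimethoxyphenyl)cyclohex-4-ene-1,2-dicarboxylate (trans esters, cis aryl groups; the same compound reads 1R,2R,3S,6R if the ring is numbered from the other ester carbon)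
Conditions: (R)-1-(2-methylphenyl)-3,3-diphenyltetrahydro-1H,3H-pyrrolo[1,2-c][1,3,2]oxazaborole (20 mol %), HN(SO2CF3)2 (17 mol %, kept below the oxazaborolidine so that no free acid meets the diene), CH2Cl2, −20 °C → rt; Et3N quench
Reagents that add atoms: none
Why: The protonated oxazaborolidine binds one ester carbonyl of 5 at boron, which lowers the LUMO of the alkene, and the s-cis form of the electron-rich diene 4 then adds in a concerted, suprafacial [4+2] Diels–Alder process. The closest known reaction type is the enantioselective Diels–Alder reaction of fumarate diesters with acyclic 1,3-dienes catalysed by this same family of cationic boron Lewis acids. The one new ring, the cyclohexene, closes by intermolecular [4+2] cycloaddition in which the two diene termini bond to the two fumarate carbons (the future C3–C7 and C4–C7' bonds). C1 and C2 become trans because the E geometry of 5 is carried through the concerted addition, and their absolute R,R sense is set by the catalyst, whose phenyl group covers one face of the bound s-trans enoate so that the diene meets the Re,Re face; C3 and C6 become mutually cis because both termini of the E,E diene bond on the same face of 4, and their relation to the esters follows from the same face choice, since endo and exo approaches of a C2-symmetric trans dienophile to a symmetric diene give one compound. The only selectivity the step must supply is therefore the enantioface of 5, which the catalyst secures, helped by the C2 symmetry of 5 (both carbonyls are equivalent binding sites); the two aryl-bearing centres are erased in step 5, so only the ester-bearing pair has to be enantiopure.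

**Step 4**
Reactants: 6 diethyl (1R,2R,3R,6S)-3,6-bis(3,4-dimethoxyphenyl)cyclohex-4-ene-1,2-dicarboxylate
Product: 8 diethyl (2R,3R)-2-[(1R)-1-(3,4-dimethoxyphenyl)-2-oxoethyl]-3-[(1S)-1-(3,4-dimethoxyphenyl)-2-oxoethyl]butanedioate, via cis-4,5-diol 7 (not isolated)
Conditions: OsO4 (3 mol %), NaIO4 (4 equiv), 2,6-lutidine (2 equiv), dioxane–H2O (3:1), rt; extractive work-up, dried crude used at once
Reagents that add atoms: osmium tetroxide, O=[Os](=O)(=O)=O (catalytic oxygen carrier); sodium periodate, [Na+].[O-]I(=O)(=O)=O; water, O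
Why: Lemieux–Johnson oxidation: OsO4 dihydroxylates the only alkene from the face opposite the two cis aryl groups and periodate cleaves the glycol, while esters and veratryl rings are inert and the lutidine buffer limits over-oxidation; the configuration at the two aldehyde-bearing carbons is of no consequence because both become CH2 in step 5.

**Step 5**
Reactants: 8 diethyl (2R,3R)-2-[(1R)-1-(3,4-dimethoxyphenyl)-2-oxoethyl]-3-[(1S)-1-(3,4-dimethoxyphenyl)-2-oxoethyl]butanedioate
Product: 9 diethyl (2R,3R)-2,3-bis(3,4-dimethoxybenzyl)butanedioate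
Conditions: RhCl(PPh3)3 (2.3 equiv), degassed xylene, 130 °C
Reagents that add atoms: none
Why: Tsuji–Wilkinson decarbonylation: each formyl C–H adds oxidatively to monovalent rhodium, CO migrates to the metal and C–H reductive elimination leaves a benzylic CH2, the CO staying bound as RhCl(CO)(PPh3)2 (hence one equivalent per aldehyde); C2 and C3 take no part under these neutral conditions and keep the R,R configuration.

**Step 6**
Reactants: 9 diethyl (2R,3R)-2,3-bis(3,4-dimethoxybenzyl)butanedioate
Product: 10 (2R,3R)-2,3-bis(3,4-dimethoxybenzyl)butane-1,4-diol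
Conditions: LiAlH4 (2 equiv), THF, 0 °C → rt; aqueous NaOH work-up
Reagents that add atoms: none
Why: Hydride reduction of both esters with LiAlH4 (acyl substitution, then reduction of the aldehyde stage), which does not enolise the esters at low temperature, so the two stereocenters are carried over unchanged.

**Step 7**
Reactants: 10 (2R,3R)-2,3-bis(3,4-dimethoxybenzyl)butane-1,4-diol
Product: 12 (3R,4R)-3,4-bis(3,4-dimethoxybenzyl)tetrahydrofuran, via mono-tosylate 11 (not isolated)
Conditions: TsCl (1.1 equiv), pyridine, 0 °C → 60 °C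
Reagents that add atoms: none
Why: Cyclodehydration by mono-tosylation of one primary alcohol (the two are equivalent by C2 symmetry) followed by intramolecular Williamson-type 5-exo-tet SN2 displacement by the other hydroxyl; substitution occurs at a primary carbon, so C3 and C4 keep the R,R configuration.

**Compound list**

1 | 3,4-dimethoxybenzyl chloride | COc1ccc(CCl)cc1OC | starting material
2 | diethyl (3,4-dimethoxybenzyl)phosphonate | CCOP(=O)(Cc1ccc(OC)c(OC)c1)OCC | intermediate
3 | (E)-3-(3,4-dimethoxyphenyl)prop-2-enal | COc1ccc(/C=C/C=O)cc1OC | starting material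
4 | (1E,3E)-1,4-bis(3,4-dimethoxyphenyl)buta-1,3-diene | COc1ccc(/C=C/C=C/c2ccc(OC)c(OC)c2)cc1OC | intermediate
5 | diethyl fumarate | CCOC(=O)/C=C/C(=O)OCC | starting material
6 | diethyl (1R,2R,3R,6S)-3,6-bis(3,4-dimethoxyphenyl)cyclohex-4-ene-1,2-dicarboxylate | CCOC(=O)[C@H]1[C@H](C(=O)OCC)[C@@H](c2ccc(OC)c(OC)c2)C=C[C@H]1c3ccc(OC)c(OC)c3 | intermediate
7 | diethyl (1R,2R,3R,4R,5S,6S)-3,6-bis(3,4-dimethoxyphenyl)-4,5-dihydroxycyclohexane-1,2-dicarboxylate (cis diol on the face opposite the aryl groups) | CCOC(=O)[C@H]1[C@H](C(=O)OCC)[C@@H](c2ccc(OC)c(OC)c2)[C@H](O)[C@H](O)[C@H]1c3ccc(OC)c(OC)c3 | intermediate (not isolated)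
8 | diethyl (2R,3R)-2-[(1R)-1-(3,4-dimethoxyphenyl)-2-oxoethyl]-3-[(1S)-1-(3,4-dimethoxyphenyl)-2-oxoethyl]butanedioate | CCOC(=O)[C@@H]([C@H](C(=O)OCC)[C@@H](c2ccc(OC)c(OC)c2)C=O)[C@@H](C=O)c3ccc(OC)c(OC)c3 | intermediate
9 | diethyl (2R,3R)-2,3-bis(3,4-dimethoxybenzyl)butanedioate | CCOC(=O)[C@@H]([C@H](C(=O)OCC)Cc2ccc(OC)c(OC)c2)Cc3ccc(OC)c(OC)c3 | intermediate
10 | (2R,3R)-2,3-bis(3,4-dimethoxybenzyl)butane-1,4-diol | OC[C@@H]([C@H](CO)Cc2ccc(OC)c(OC)c2)Cc3ccc(OC)c(OC)c3 | intermediate
11 | (2R,3R)-2,3-bis(3,4-dimethoxybenzyl)-4-hydroxybutyl 4-methylbenzenesulfonate | Cc1ccc(cc1)S(=O)(=O)OC[C@@H]([C@H](CO)Cc2ccc(OC)c(OC)c2)Cc3ccc(OC)c(OC)c3 | intermediate (not isolated)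
12 | (3R,4R)-3,4-bis(3,4-dimethoxybenzyl)tetrahydrofuran | COc1ccc(C[C@H]2COC[C@@H]2Cc2ccc(OC)c(OC)c2)cc1OC | target

**Step count.** Total: 7 steps. Longest linear sequence: 7 steps (1 → 2 → 4 → 6 → 8 → 9 → 10 → 12).

**Steps most likely to fail**

1. Step 3. What may go wrong: slow cycloaddition because both diene termini carry aryl groups, acid-triggered oligomerisation of the electron-rich diene, migration of the new ring alkene into conjugation with an aryl group, or insufficient face discrimination. Fallback, auxiliary control in place of catalyst control, setting out from 4: fumaryl chloride and (1S,2R,5S)-menthol (pyridine, CH2Cl2) give di-(1S,2R,5S)-menthyl fumarate F1. The mirror-image (1R,2S,5R)-menthyl ester is known to give S,S adducts with simple dienes, so this antipode is chosen. Et2AlCl (2 equiv) in toluene at −40 °C → rt should promote the Diels–Alder reaction of F1 with 4, both menthyl groups shielding the same face, to give the dimenthyl cyclohexene diester F2, which can be brought to diastereomeric purity by crystallisation. The conditions of steps 4 and 5 then lead to the dimenthyl dialdehyde F3 and the dimenthyl (2R,3R)-2,3-bis(3,4-dimethoxybenzyl)butanedioate F4. LiAlH4 in THF at reflux releases the auxiliary and rejoins the route at 10.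

2. Step 5. What may go wrong: β-hydride elimination from the benzylic alkylrhodium hydride before C–H reductive elimination, which would give arylidene succinates and erase the C2/C3 centres; stalling after the first CO loss; thermal aldol condensation of the dialdehyde. Fallback, oxidation and radical decarboxylation in place of decarbonylation at the metal, setting out from 8: Pinnick oxidation (NaClO2, NaH2PO4, 2-methyl-2-butene, t-BuOH–H2O) gives the diacid (2R,3S,4S,5S)-2,5-bis(3,4-dimethoxyphenyl)-3,4-bis(ethoxycarbonyl)hexanedioic acid F5 (same spatial arrangement as 8; the S labels at C3/C4 arise from a priority change). DCC, 1-hydroxypyridine-2(1H)-thione and catalytic DMAP in CH2Cl2 in the dark give the bis(2-thioxopyridin-1(2H)-yl) ester F6. Visible-light irradiation with t-BuSH in THF then effects Barton reductive decarboxylation; each benzylic radical is quenched by the thiol and the ester-bearing centres never become radical or anionic. The fallback rejoins the route at 9.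

3. Step 4. What may go wrong: enolisation of the α-aryl aldehydes as they form, followed by intramolecular aldol closure of the 1,6-dialdehyde to a cyclopentene, or hydration and over-oxidation in the aqueous medium. Fallback, closing the oxolane before opening the cyclohexene, setting out from 6: LiAlH4 (THF, 0 °C → rt) gives [(1R,2R,3R,6S)-3,6-bis(3,4-dimethoxyphenyl)cyclohex-4-ene-1,2-diyl]dimethanol F7. Mitsunobu cyclodehydration (PPh3, DIAD, THF) gives the trans-fused ether (3aR,4R,7S,7aR)-4,7-bis(3,4-dimethoxyphenyl)-1,3,3a,4,7,7a-hexahydro-2-benzofuran F8. The conditions of step 4 then give the oxolane dialdehyde (2R)-2-(3,4-dimethoxyphenyl)-2-[(3S,4S)-4-[(1S)-1-(3,4-dimethoxyphenyl)-2-oxoethyl]oxolan-3-yl]acetaldehyde F9 (ring carbons arranged as in 12; the labels change by priority only). In F9 an aldol closure would need a trans-fused bicyclo[3.3.0]octane and no ester α-hydrogen is present. RhCl(PPh3)3 (2.3 equiv, xylene, 130 °C) then removes both formyl groups, and the fallback rejoins the route at 12.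

**Further compounds**

F1 | step 3 | bis[(1S,2R,5S)-5-methyl-2-(propan-2-yl)cyclohexyl] (2E)-but-2-enedioate | CC(C)[C@H]1CC[C@H](C)C[C@@H]1OC(=O)/C=C/C(=O)O[C@H]1C[C@@H](C)CC[C@@H]1C(C)C
F2 | step 3 | bis[(1S,2R,5S)-5-methyl-2-(propan-2-yl)cyclohexyl] (1R,2R,3R,6S)-3,6-bis(3,4-dimethoxyphenyl)cyclohex-4-ene-1,2-dicarboxylate | CC(C)[C@H]4CC[C@H](C)C[C@@H]4OC(=O)[C@H]1[C@H](C(=O)O[C@H]5C[C@@H](C)CC[C@@H]5C(C)C)[C@@H](c2ccc(OC)c(OC)c2)C=C[C@H]1c3ccc(OC)c(OC)c3
F3 | step 3 | bis[(1S,2R,5S)-5-methyl-2-(propan-2-yl)cyclohexyl] (2R,3R)-2-[(1R)-1-(3,4-dimethoxyphenyl)-2-oxoethyl]-3-[(1S)-1-(3,4-dimethoxyphenyl)-2-oxoethyl]butanedioate | CC(C)[C@H]4CC[C@H](C)C[C@@H]4OC(=O)[C@@H]([C@H](C(=O)O[C@H]5C[C@@H](C)CC[C@@H]5C(C)C)[C@@H](c2ccc(OC)c(OC)c2)C=O)[C@@H](C=O)c3ccc(OC)c(OC)c3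
F4 | step 3 | bis[(1S,2R,5S)-5-methyl-2-(propan-2-yl)cyclohexyl] (2R,3R)-2,3-bis(3,4-dimethoxybenzyl)butanedioate | CC(C)[C@H]4CC[C@H](C)C[C@@H]4OC(=O)[C@@H]([C@H](C(=O)O[C@H]5C[C@@H](C)CC[C@@H]5C(C)C)Cc2ccc(OC)c(OC)c2)Cc3ccc(OC)c(OC)c3
F5 | step 5 | (2R,3S,4S,5S)-2,5-bis(3,4-dimethoxyphenyl)-3,4-bis(ethoxycarbonyl)hexanedioic acid | CCOC(=O)[C@@H]([C@H](C(=O)OCC)[C@@H](c2ccc(OC)c(OC)c2)C(O)=O)[C@@H](C(O)=O)c3ccc(OC)c(OC)c3
F6 | step 5 | 3,4-diethyl 1,6-bis(2-thioxopyridin-1(2H)-yl) (2R,3S,4S,5S)-2,5-bis(3,4-dimethoxyphenyl)hexane-1,3,4,6-tetracarboxylate-type bis(thiohydroxamate) ester of F5 | CCOC(=O)[C@@H]([C@H](C(=O)OCC)[C@@H](c2ccc(OC)c(OC)c2)C(=O)ON4C=CC=CC4=S)[C@@H](C(=O)ON5C=CC=CC5=S)c3ccc(OC)c(OC)c3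
F7 | step 4 | [(1R,2R,3R,6S)-3,6-bis(3,4-dimethoxyphenyl)cyclohex-4-ene-1,2-diyl]dimethanol | OC[C@H]1[C@H](CO)[C@@H](c2ccc(OC)c(OC)c2)C=C[C@H]1c3ccc(OC)c(OC)c3
F8 | step 4 | (3aR,4R,7S,7aR)-4,7-bis(3,4-dimethoxyphenyl)-1,3,3a,4,7,7a-hexahydro-2-benzofuran | O1C[C@H]2[C@H](C1)[C@@H](c3ccc(OC)c(OC)c3)C=C[C@H]2c4ccc(OC)c(OC)c4
F9 | step 4 | (2R)-2-(3,4-dimethoxyphenyl)-2-[(3S,4S)-4-[(1S)-1-(3,4-dimethoxyphenyl)-2-oxoethyl]oxolan-3-yl]acetaldehyde | O1C[C@@H]([C@H](C1)[C@@H](c2ccc(OC)c(OC)c2)C=O)[C@@H](C=O)c3ccc(OC)c(OC)c3
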